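**Strategy.** The ring is numbered from the carbonyl carbon (C1); C7 is the hydroxymethyl carbon on C2. The cyclohexenone is cut at C3–C4 and C5–C6 into a (Z)-enol ether of 3-methylbutanal (C4, C5) and a 2-silyloxy diene that already carries the C6 ester (C3, C2, C1, C6). The key step exploits the 1,5-relationship of the C7 hydroxyl oxygen and the C4 oxygen across C2=C3. A temporary di(propan-2-yl)silylene bridge joins these two oxygens, and a thermal type 2 intramolecular Diels–Alder reaction then closes the carbocycle, forms both bonds and sets the all-cis C4/C5/C6 array in one operation. The precursor is an acyclic, achiral silaketal triene.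

Key step: step 8

Remark: TBSO = (tert-butyldimethylsilyl)oxy. Triene 16 is achiral, so compounds 17 to 22 are racemic and the enantiomer is selected in step 12; the SMILES of racemic compounds show the enantiomer that leads to the target.

**Step 1**
Reactants: 1 2-(TBSO)acetaldehyde; 2 ethyl 2-(triphenyl-λ5-phosphanylidene)propanoate
Product: 3 ethyl (2E)-2-methyl-4-(TBSO)but-2-enoate
Conditions: CH2Cl2, rt
Reagents that add atoms: none
Why: Wittig olefination with a stabilised α-methyl ylide should give the trisubstituted E-enoate.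

**Step 2**
Reactants: 3 ethyl (2E)-2-methyl-4-(TBSO)but-2-enoate
Product: 4 (2E)-2-methyl-4-(TBSO)but-2-enoic acid
Conditions: LiOH, THF/MeOH/H2O, rt; then 1 M HCl to pH 4, 0 °C
Reagents that add atoms: lithium hydroxide, [Li+].[OH-]
Why: Ester saponification; the primary silyl ether should survive hydroxide and a brief cold acidification.

**Step 3**
Reactants: 5 3-methylbut-1-yne
Product: 6 (1Z)-3-methylbut-1-en-1-yl acetate
Conditions: AcOH, Ru(η3-CH2C(CH3)CH2)2(Ph2P(CH2)4PPh2) (1 mol %), toluene, 65 °C, sealed tube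
Reagents that add atoms: acetic acid, CC(=O)O
Why: Ruthenium-catalysed anti-Markovnikov addition of a carboxylic acid to a terminal alkyne should give the (Z)-enol ester, which fixes the geometry of the later dienophile.

**Step 4**
Reactants: 6 (1Z)-3-methylbut-1-en-1-yl acetate; 7 2-bromoprop-2-en-1-ol
Product: 10 [(2-bromoprop-2-en-1-yl)oxy]{[(1Z)-3-methylbut-1-en-1-yl]oxy}di(propan-2-yl)silane, via potassium (1Z)-3-methylbut-1-en-1-olate 8 (not isolated), via chloro(enoxy)di(propan-2-yl)silane 9 (not isolated)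
Conditions: KOtBu, THF, −78 °C; cannulated into iPr2SiCl2, THF, −78 °C; then 7, imidazole, −78 °C to rt
Reagents that add atoms: dichlorodi(propan-2-yl)silane, CC(C)[Si](Cl)(Cl)C(C)C
Why: Alkoxide cleavage of the enol acetate should release the (Z)-enolate with retention of geometry, and stepwise O-silylation of enolate and alcohol at the hindered dichlorosilane (unsymmetrical silaketal formation) should give 10.

**Step 5**
Reactants: 10 [(2-bromoprop-2-en-1-yl)oxy]{[(1Z)-3-methylbut-1-en-1-yl]oxy}di(propan-2-yl)silane; 11 2-chloro-N-methoxy-N-methylacetamide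
Product: 13 1-chloro-3-{[({[(1Z)-3-methylbut-1-en-1-yl]oxy}di(propan-2-yl)silyl)oxy]methyl}but-3-en-2-one, via vinyllithium 12 (not isolated)
Conditions: tert-BuLi (2.05 equiv), Et2O, −78 °C; then 11, −78 to −40 °C; aq. NH4Cl
Reagents that add atoms: none
Why: Bromine–lithium exchange followed by Weinreb ketone synthesis; the chelated tetrahedral adduct should prevent over-addition and release the chloromethyl enone on work-up.

**Step 6**
Reactants: 13 1-chloro-3-{[({[(1Z)-3-methylbut-1-en-1-yl]oxy}di(propan-2-yl)silyl)oxy]methyl}but-3-en-2-one; 4 (2E)-2-methyl-4-(TBSO)but-2-enoic acid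
Product: 15 3-{[({[(1Z)-3-methylbut-1-en-1-yl]oxy}di(propan-2-yl)silyl)oxy]methyl}-2-oxobut-3-en-1-yl (2E)-2-methyl-4-(TBSO)but-2-enoate, via cesium carboxylate 14 (not isolated)
Conditions: 4, Cs2CO3 (0.55 equiv), DMF, rt; then 13, 0 °C to rt
Reagents that add atoms: none
Why: SN2 displacement of the activated α-chloro ketone by the carboxylate (O-alkylation) should install the C6 ester under conditions that leave both silicon groups intact.

**Step 7**
Reactants: 15 3-{[({[(1Z)-3-methylbut-1-en-1-yl]oxy}di(propan-2-yl)silyl)oxy]methyl}-2-oxobut-3-en-1-yl (2E)-2-methyl-4-(TBSO)but-2-enoate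
Product: 16 (1Z)-3-{[({[(1Z)-3-methylbut-1-en-1-yl]oxy}di(propan-2-yl)silyl)oxy]methyl}-2-(TBSO)buta-1,3-dien-1-yl (2E)-2-methyl-4-(TBSO)but-2-enoate
Conditions: TBSOTf, Et3N, CH2Cl2, −78 to 0 °C
Reagents that add atoms: tert-butyldimethylsilyl trifluoromethanesulfonate, CC(C)(C)[Si](C)(C)OS(=O)(=O)C(F)(F)F
Why: Soft enolisation (silyl triflate and amine) at the only enolisable position should give the 2-silyloxy diene, the Z enol ether (silyloxy cis to acyloxy) being favoured by allylic strain.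

**Step 8**
Reactants: 16 (1Z)-3-{[({[(1Z)-3-methylbut-1-en-1-yl]oxy}di(propan-2-yl)silyl)oxy]methyl}-2-(TBSO)buta-1,3-dien-1-yl (2E)-2-methyl-4-(TBSO)but-2-enoate
Product: 17 rac-all-cis cycloadduct 3,3,9-tri(propan-2-yl)-7-(TBSO)-2,4-dioxa-3-silabicyclo[4.3.1]dec-6-en-8-yl (2E)-2-methyl-4-(TBSO)but-2-enoate
Conditions: toluene (0.01 M), BHT (cat.), 200 °C, sealed tube
Reagents that add atoms: none
Why: On heating, the (Z)-enol ether (C4=C5) should add suprafacially to the s-cis 2-silyloxy diene (C3=C2–C1=C6) in a concerted [4+2] cycloaddition; the closest known reaction type is the type 2 intramolecular Diels–Alder reaction of 2-substituted dienes through a disposable silicon (silaketal) tether. The carbocycle closes in the [4+2] mode and the seven-membered ring C2–C7–O–Si–O–C4–C3 closes with it, giving a bridged bicycle whose bridgehead double bond is the C2=C1 silyl enol ether. C4 and C5 become cis because the Z geometry of the enol ether is transferred. C6 becomes cis to both because the four-atom tether can reach from C7 only to an endo oxygen on C4, which places the isopropyl group endo as well, while the (Z)-silyl enol ether holds the C6 acyloxy group in the outside position of the diene. The step needs meta regiochemistry (C4 to C3 and not to C6) and endo topology; both are secured by the tether length and not by electronics, so an unactivated electron-rich dienophile is used at the price of a high temperature. The absolute configuration is not controlled, so 17 should form as the racemate.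

**Step 9**
Reactants: 17 rac-all-cis cycloadduct 3,3,9-tri(propan-2-yl)-7-(TBSO)-2,4-dioxa-3-silabicyclo[4.3.1]dec-6-en-8-yl (2E)-2-methyl-4-(TBSO)but-2-enoate
Product: 18 rac-7-oxo-6-(phenylselanyl)-3,3,9-tri(propan-2-yl)-2,4-dioxa-3-silabicyclo[4.3.1]decan-8-yl (2E)-2-methyl-4-(TBSO)but-2-enoate
Conditions: PhSeCl, CH2Cl2, −78 °C
Reagents that add atoms: benzeneselenenyl chloride, Cl[Se]c1ccccc1
Why: Electrophilic α-selenenylation of the regiodefined silyl enol ether; the new quaternary centre at C2 has only one possible configuration because C7 is held in the bridge.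

**Step 10**
Reactants: 18 rac-7-oxo-6-(phenylselanyl)-3,3,9-tri(propan-2-yl)-2,4-dioxa-3-silabicyclo[4.3.1]decan-8-yl (2E)-2-methyl-4-(TBSO)but-2-enoate
Product: 21 rac-(4S,5S,6S)-4-hydroxy-6-{[(2E)-4-hydroxy-2-methylbut-2-enoyl]oxy}-2-(hydroxymethyl)-5-(propan-2-yl)cyclohex-2-en-1-one, via triol selenide 19 (not isolated), via selenoxide 20 (not isolated)
Conditions: HF·pyridine, pyridine, THF, 0 °C to rt; then 30% aq. H2O2, 0 °C to rt
Reagents that add atoms: none
Why: Fluoride desilylation opens the silicon bridge and frees the three hydroxyls, and selenide oxidation followed by syn selenoxide elimination should go toward C3 and away from the oxygen-bearing C7 to give the C2=C3 enone.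

**Step 11**
Reactants: 21 rac-(4S,5S,6S)-4-hydroxy-6-{[(2E)-4-hydroxy-2-methylbut-2-enoyl]oxy}-2-(hydroxymethyl)-5-(propan-2-yl)cyclohex-2-en-1-one
Product: 22 rac-(4S,5S,6S)-4-hydroxy-6-{[(2E)-2-methyl-4-(TBSO)but-2-enoyl]oxy}-5-(propan-2-yl)-2-[(TBSO)methyl]cyclohex-2-en-1-one
Conditions: TBSCl (2.2 equiv), imidazole, CH2Cl2, −20 to 0 °C
Reagents that add atoms: tert-butyl(chloro)dimethylsilane, CC(C)(C)[Si](C)(C)Cl
Why: Silyl ether formation at the two primary allylic hydroxyls should be much faster than at the hindered secondary C4 hydroxyl.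

**Step 12**
Reactants: 22 rac-(4S,5S,6S)-4-hydroxy-6-{[(2E)-2-methyl-4-(TBSO)but-2-enoyl]oxy}-5-(propan-2-yl)-2-[(TBSO)methyl]cyclohex-2-en-1-one
Product: 23 (4S,5S,6S)-4-hydroxy-6-{[(2E)-2-methyl-4-(TBSO)but-2-enoyl]oxy}-5-(propan-2-yl)-2-[(TBSO)methyl]cyclohex-2-en-1-one
Conditions: Burkholderia cepacia lipase (Amano PS), vinyl acetate, tert-butyl methyl ether, 30 °C, run to just over half conversion
Reagents that add atoms: none
Why: Lipase-catalysed acylative kinetic resolution of a secondary allylic alcohol; by the empirical rule for lipases the enantiomer with an R carbinol (isopropyl-bearing C5 as the large group) should be acetylated, leaving the 4S alcohol 23.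

**Step 13**
Reactants: 23 (4S,5S,6S)-4-hydroxy-6-{[(2E)-2-methyl-4-(TBSO)but-2-enoyl]oxy}-5-(propan-2-yl)-2-[(TBSO)methyl]cyclohex-2-en-1-one; 24 (2Z)-2-methylbut-2-enoic acid (angelic acid)
Product: 26 (4S,5S,6S)-4-{[(2Z)-2-methylbut-2-enoyl]oxy}-6-{[(2E)-2-methyl-4-(TBSO)but-2-enoyl]oxy}-5-(propan-2-yl)-2-[(TBSO)methyl]cyclohex-2-en-1-one, via mixed anhydride 25 (not isolated)
Conditions: 24, 2,4,6-trichlorobenzoyl chloride, Et3N, toluene, rt; then 23, toluene, 75 °C
Reagents that add atoms: none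
Why: Yamaguchi esterification through the preformed mixed anhydride, run without a nucleophilic catalyst so that the Z geometry of the angeloyl group is kept; C4 reacts at oxygen and keeps its configuration.

**Step 14**
Reactants: 26 (4S,5S,6S)-4-{[(2Z)-2-methylbut-2-enoyl]oxy}-6-{[(2E)-2-methyl-4-(TBSO)but-2-enoyl]oxy}-5-(propan-2-yl)-2-[(TBSO)methyl]cyclohex-2-en-1-one
Product: 27 (4S,5S,6S)-6-{[(2E)-4-hydroxy-2-methylbut-2-enoyl]oxy}-2-(hydroxymethyl)-4-{[(2Z)-2-methylbut-2-enoyl]oxy}-5-(propan-2-yl)cyclohex-2-en-1-one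
Conditions: HF·pyridine, pyridine, THF, 0 °C to rt
Reagents that add atoms: none
Why: Buffered acidic fluoride desilylation of the two primary silyl ethers should leave both esters, the enone and the epimerisable C6 untouched.

**Compound list**

1 | 2-[(tert-butyldimethylsilyl)oxy]acetaldehyde | O=CCO[Si](C)(C)C(C)(C)C | starting material
2 | ethyl 2-(triphenyl-λ5-phosphanylidene)propanoate | CCOC(=O)C(C)=P(c1ccccc1)(c1ccccc1)c1ccccc1 | starting material
3 | ethyl (2E)-2-methyl-4-(TBSO)but-2-enoate | CCOC(=O)/C(C)=C/CO[Si](C)(C)C(C)(C)C | intermediate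
4 | (2E)-2-methyl-4-(TBSO)but-2-enoic acid | OC(=O)/C(C)=C/CO[Si](C)(C)C(C)(C)C | intermediate
5 | 3-methylbut-1-yne | CC(C)C#C | starting material
6 | (1Z)-3-methylbut-1-en-1-yl acetate | CC(=O)O/C=C\C(C)C | intermediate
7 | 2-bromoprop-2-en-1-ol | OCC(Br)=C | starting material
8 | potassium (1Z)-3-methylbut-1-en-1-olate | CC(C)/C=C\[O-].[K+] | intermediate
9 | chloro{[(1Z)-3-methylbut-1-en-1-yl]oxy}di(propan-2-yl)silane | CC(C)/C=C\O[Si](Cl)(C(C)C)C(C)C | intermediate
10 | [(2-bromoprop-2-en-1-yl)oxy]{[(1Z)-3-methylbut-1-en-1-yl]oxy}di(propan-2-yl)silane | BrC(=C)CO[Si](C(C)C)(C(C)C)O/C=C\C(C)C | intermediate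
11 | 2-chloro-N-methoxy-N-methylacetamide | ClCC(=O)N(C)OC | starting material
12 | [(2-lithioprop-2-en-1-yl)oxy]{[(1Z)-3-methylbut-1-en-1-yl]oxy}di(propan-2-yl)silane | [Li]C(=C)CO[Si](C(C)C)(C(C)C)O/C=C\C(C)C | intermediate
13 | 1-chloro-3-{[({[(1Z)-3-methylbut-1-en-1-yl]oxy}di(propan-2-yl)silyl)oxy]methyl}but-3-en-2-one | C=C(CO[Si](C(C)C)(C(C)C)O/C=C\C(C)C)C(=O)CCl | intermediate
14 | cesium (2E)-2-methyl-4-(TBSO)but-2-enoate | [Cs+].[O-]C(=O)/C(C)=C/CO[Si](C)(C)C(C)(C)C | intermediate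
15 | 3-{[({[(1Z)-3-methylbut-1-en-1-yl]oxy}di(propan-2-yl)silyl)oxy]methyl}-2-oxobut-3-en-1-yl (2E)-2-methyl-4-(TBSO)but-2-enoate | C=C(CO[Si](C(C)C)(C(C)C)O/C=C\C(C)C)C(=O)COC(=O)/C(C)=C/CO[Si](C)(C)C(C)(C)C | intermediate
16 | (1Z)-3-{[({[(1Z)-3-methylbut-1-en-1-yl]oxy}di(propan-2-yl)silyl)oxy]methyl}-2-(TBSO)buta-1,3-dien-1-yl (2E)-2-methyl-4-(TBSO)but-2-enoate | C=C(CO[Si](C(C)C)(C(C)C)O/C=C\C(C)C)/C(O[Si](C)(C)C(C)(C)C)=C/OC(=O)/C(C)=C/CO[Si](C)(C)C(C)(C)C | intermediate
17 | rac-3,3,9-tri(propan-2-yl)-7-(TBSO)-2,4-dioxa-3-silabicyclo[4.3.1]dec-6-en-8-yl (2E)-2-methyl-4-(TBSO)but-2-enoate; the C1–O2 bond, the C9 isopropyl group and the C8 ester oxygen lie on one face of the carbocycle | O1[C@H]2CC(CO[Si]1(C(C)C)C(C)C)=C(O[Si](C)(C)C(C)(C)C)[C@@H](OC(=O)/C(C)=C/CO[Si](C)(C)C(C)(C)C)[C@H]2C(C)C | intermediate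
18 | rac-7-oxo-6-(phenylselanyl)-3,3,9-tri(propan-2-yl)-2,4-dioxa-3-silabicyclo[4.3.1]decan-8-yl (2E)-2-methyl-4-(TBSO)but-2-enoate; phenylselanyl on the face opposite to the silicon bridge | O1[C@H]2C[C@](CO[Si]1(C(C)C)C(C)C)([Se]c3ccccc3)C(=O)[C@@H](OC(=O)/C(C)=C/CO[Si](C)(C)C(C)(C)C)[C@H]2C(C)C | intermediate
19 | rac-(2R,4S,5S,6S)-4-hydroxy-6-{[(2E)-4-hydroxy-2-methylbut-2-enoyl]oxy}-2-(hydroxymethyl)-2-(phenylselanyl)-5-(propan-2-yl)cyclohexan-1-one | O[C@H]1C[C@](CO)([Se]c2ccccc2)C(=O)[C@@H](OC(=O)/C(C)=C/CO)[C@H]1C(C)C | intermediate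
20 | selenoxide of 19 (configuration at selenium not defined) | O[C@H]1C[C@](CO)([Se](=O)c2ccccc2)C(=O)[C@@H](OC(=O)/C(C)=C/CO)[C@H]1C(C)C | intermediate
21 | rac-(4S,5S,6S)-4-hydroxy-6-{[(2E)-4-hydroxy-2-methylbut-2-enoyl]oxy}-2-(hydroxymethyl)-5-(propan-2-yl)cyclohex-2-en-1-one | O[C@H]1C=C(CO)C(=O)[C@@H](OC(=O)/C(C)=C/CO)[C@H]1C(C)C | intermediate
22 | rac-(4S,5S,6S)-4-hydroxy-6-{[(2E)-2-methyl-4-(TBSO)but-2-enoyl]oxy}-5-(propan-2-yl)-2-[(TBSO)methyl]cyclohex-2-en-1-one (racemate) | O[C@H]1C=C(CO[Si](C)(C)C(C)(C)C)C(=O)[C@@H](OC(=O)/C(C)=C/CO[Si](C)(C)C(C)(C)C)[C@H]1C(C)C | intermediate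
23 | (4S,5S,6S)-4-hydroxy-6-{[(2E)-2-methyl-4-(TBSO)but-2-enoyl]oxy}-5-(propan-2-yl)-2-[(TBSO)methyl]cyclohex-2-en-1-one (single enantiomer) | O[C@H]1C=C(CO[Si](C)(C)C(C)(C)C)C(=O)[C@@H](OC(=O)/C(C)=C/CO[Si](C)(C)C(C)(C)C)[C@H]1C(C)C | intermediate
24 | (2Z)-2-methylbut-2-enoic acid (angelic acid) | C/C=C(/C)C(=O)O | starting material
25 | (2Z)-2-methylbut-2-enoic 2,4,6-trichlorobenzoic anhydride | C/C=C(/C)C(=O)OC(=O)c1c(Cl)cc(Cl)cc1Cl | intermediate
26 | (4S,5S,6S)-4-{[(2Z)-2-methylbut-2-enoyl]oxy}-6-{[(2E)-2-methyl-4-(TBSO)but-2-enoyl]oxy}-5-(propan-2-yl)-2-[(TBSO)methyl]cyclohex-2-en-1-one | C/C=C(/C)C(=O)O[C@H]1C=C(CO[Si](C)(C)C(C)(C)C)C(=O)[C@@H](OC(=O)/C(C)=C/CO[Si](C)(C)C(C)(C)C)[C@H]1C(C)C | intermediate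
27 | (4S,5S,6S)-6-{[(2E)-4-hydroxy-2-methylbut-2-enoyl]oxy}-2-(hydroxymethyl)-4-{[(2Z)-2-methylbut-2-enoyl]oxy}-5-(propan-2-yl)cyclohex-2-en-1-one | C/C=C(/C)C(=O)O[C@H]1C=C(CO)C(=O)[C@@H](OC(=O)/C(C)=C/CO)[C@H]1C(C)C | target

**Totals.** Total steps: 14. Longest linear sequence: 12 steps (steps 3 to 14, from 5).

**Steps most likely to fail**

Step 8. Diene and dienophile are both electron-rich, so the cycloaddition may be slower than thermal decomposition of the silyl enol ethers, and the bridgehead alkene adds strain. The fallback keeps the temporary silicon connection but uses a vinylsilane as the tethered dienophile and creates the C4 oxygen by Tamao–Fleming oxidation. It sets out from 7 and comes back at 21.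
- Alcohol 7 would be silylated with chlorodi(propan-2-yl)silane and imidazole to [(2-bromoprop-2-en-1-yl)oxy]di(propan-2-yl)silane F1.
- Trans-hydrosilylation of alkyne 5 with F1 ([RuCl2(p-cymene)]2, CH2Cl2) should give the (Z)-alkenylsilane [(2-bromoprop-2-en-1-yl)oxy][(1Z)-3-methylbut-1-en-1-yl]di(propan-2-yl)silane F2.
- Bromine–lithium exchange and addition to 11 would give the chloromethyl enone F3; displacement with the cesium salt of 4 would give the ester F4; TBSOTf and Et3N would give the triene F5.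
- Heating F5 should give the type 2 cycloadduct F6, a 3-oxa-2-silabicyclo[3.3.1]non-5-ene in which C4–Si, the isopropyl group and the C6 ester are cis for the same geometric reasons.
- PhSeCl would give the selenide F7. Tamao–Fleming oxidation (KF, KHCO3, H2O2; C–Si to C–OH with retention, with oxidation and elimination of the selenide) followed by HF·pyridine would give 21.

Step 12. The lipase may not accept the hindered C4 alcohol, or may discriminate the enantiomers poorly. The fallback replaces the enzyme by non-enzymatic acyl-transfer catalysis; it sets out from 22 and comes back at 23. Compound 22 would be treated with 2-methylpropanoic anhydride, iPr2NEt and the enantiomer of the chiral isothiourea benzotetramisole that acylates the 4R alcohol faster (CHCl3, 0 °C). Unreacted 23 would be recovered; no new compound lies on the way.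

Step 13. The angeloyl unit may isomerise from Z to E, the acylation of the hindered C4 hydroxyl may be slow, and the warm basic medium may epimerise C6. The fallback builds the angelate double bond on the ester instead of transferring it; it sets out from 23 and comes back at 26. Alcohol 23 would be esterified with 2-[bis(2-methylphenoxy)phosphoryl]propanoic acid (DCC, DMAP cat., CH2Cl2, 0 °C) to the phosphonate ester F8. A Z-selective Horner–Wadsworth–Emmons olefination of F8 with acetaldehyde (KN(SiMe3)2, 18-crown-6, THF, −78 °C) should then give 26.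

**Further compounds**

F1 | step 8 | [(2-bromoprop-2-en-1-yl)oxy]di(propan-2-yl)silane | BrC(=C)CO[SiH](C(C)C)C(C)C
F2 | step 8 | [(2-bromoprop-2-en-1-yl)oxy][(1Z)-3-methylbut-1-en-1-yl]di(propan-2-yl)silane | BrC(=C)CO[Si](C(C)C)(C(C)C)/C=C\C(C)C
F3 | step 8 | 1-chloro-3-[({[(1Z)-3-methylbut-1-en-1-yl]di(propan-2-yl)silyl}oxy)methyl]but-3-en-2-one | C=C(CO[Si](C(C)C)(C(C)C)/C=C\C(C)C)C(=O)CCl
F4 | step 8 | 3-[({[(1Z)-3-methylbut-1-en-1-yl]di(propan-2-yl)silyl}oxy)methyl]-2-oxobut-3-en-1-yl (2E)-2-methyl-4-(TBSO)but-2-enoate | C=C(CO[Si](C(C)C)(C(C)C)/C=C\C(C)C)C(=O)COC(=O)/C(C)=C/CO[Si](C)(C)C(C)(C)C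
F5 | step 8 | (1Z)-3-[({[(1Z)-3-methylbut-1-en-1-yl]di(propan-2-yl)silyl}oxy)methyl]-2-(TBSO)buta-1,3-dien-1-yl (2E)-2-methyl-4-(TBSO)but-2-enoate | C=C(CO[Si](C(C)C)(C(C)C)/C=C\C(C)C)/C(O[Si](C)(C)C(C)(C)C)=C/OC(=O)/C(C)=C/CO[Si](C)(C)C(C)(C)C
F6 | step 8 | rac-all-cis 2,2,8-tri(propan-2-yl)-6-(TBSO)-3-oxa-2-silabicyclo[3.3.1]non-5-en-7-yl (2E)-2-methyl-4-(TBSO)but-2-enoate | [Si]1(C(C)C)(C(C)C)[C@H]2CC(CO1)=C(O[Si](C)(C)C(C)(C)C)[C@@H](OC(=O)/C(C)=C/CO[Si](C)(C)C(C)(C)C)[C@H]2C(C)C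
F7 | step 8 | rac-6-oxo-5-(phenylselanyl)-2,2,8-tri(propan-2-yl)-3-oxa-2-silabicyclo[3.3.1]nonan-7-yl (2E)-2-methyl-4-(TBSO)but-2-enoate | [Si]1(C(C)C)(C(C)C)[C@H]2C[C@](CO1)([Se]c3ccccc3)C(=O)[C@@H](OC(=O)/C(C)=C/CO[Si](C)(C)C(C)(C)C)[C@H]2C(C)C
F0 | step 12 | none | none
F8 | step 13 | (4S,5S,6S)-4-({2-[bis(2-methylphenoxy)phosphoryl]propanoyl}oxy)-6-{[(2E)-2-methyl-4-(TBSO)but-2-enoyl]oxy}-5-(propan-2-yl)-2-[(TBSO)methyl]cyclohex-2-en-1-one | CC(C(=O)O[C@H]1C=C(CO[Si](C)(C)C(C)(C)C)C(=O)[C@@H](OC(=O)/C(C)=C/CO[Si](C)(C)C(C)(C)C)[C@H]1C(C)C)P(=O)(Oc1ccccc1C)Oc1ccccc1C
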